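The meeting had one vessel before it: a closed, stirred, isothermal flask of free enzyme, starting material, second substrate and impurity, set beside the earlier runs.

common to all: starting material 0.020 M; impurity 0.39 µM
- zeta: second substrate 1 equiv; free enzyme 0.0017 mol%; run made earlier
- delta: second substrate 1 equiv; free enzyme 0.0025 mol%; run made earlier
- eta: second substrate 0.50 equiv; free enzyme 0.0034 mol%; run made earlier
- flask: second substrate 1.00 equiv; free enzyme 0.0034 mol%

| run | time / min | target / % | starting material / % |
|---|---|---|---|
| zeta | 0.200 | 0.1 | 99.5 |
| zeta | 0.333 | 0.9 | 99.5 |
| zeta | 0.417 | 1.2 | 99.1 |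
| zeta | 0.667 | 1.4 | 98.9 |
| zeta | 1.00 | 1.3 | 98.5 |
| zeta | 1.50 | 2.1 | 98.4 |
| zeta | 2.50 | 2.3 | 98.1 |
| delta | 0.167 | 0.6 | 99.7 |
| delta | 0.333 | 0 | 99.5 |
| delta | 0.667 | 1.2 | 98.5 |
| delta | 1.00 | 2.0 | 98.1 |
| delta | 1.33 | 2.8 | 97.5 |
| delta | 2.00 | 3.6 | 96.3 |
| delta | 2.50 | 4.6 | 96.2 |
| eta | 0.500 | 1.3 | 99.2 |
| eta | 1.00 | 2.8 | 97.4 |
| eta | 1.33 | 2.8 | 96.7 |
| eta | 2.00 | 4.5 | 95.7 |
| eta | 2.50 | 5.1 | 95.2 |

(readings scatter by 0.3 percentage points)

- what may be going on: second substrate + loaded enzyme <-> second complex; second complex -> free enzyme + target; first complex <-> loaded enzyme + first product; starting material + free enzyme <-> first complex; free enzyme + impurity -> spent catalyst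

* apparent order in second substrate when 30 % of the starting material are converted (percent change of the rate of making target for one percent more second substrate charged)

The process chemist noted that this flask holds 0.680 µM enzyme against 0.39 µM impurity, and that the zeta run reads 2.3 % target at 2.50 min, slowing as a titration of the enzyme would. The kineticist replied that the delta run then keeps a small difference, 0.110 µM, so that a rate per surviving enzyme, and with it any order read from delta against eta, is poorly known.

She therefore split the question into two factors: a local order in [second substrate] as it stands, and a factor that follows from the charge. At 30 % conversion from 1.00 equiv, [second substrate] in the flask stands at 0.0140 M, and whatever extra is charged is still there, so each percent more charged raises it 1.43 percent. She named this factor the gearing, the percent rise of standing [second substrate] per percent more charged. For a local order between zero and one, she would commit only to an answer between zero and 1.43.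

The forecaster entered 1.15, using the same factor and a local order of 0.8, on the ground that “Rate therefore looks close to first order in second substrate”.

    second substrate + loaded enzyme ⇌ second complex (K = 30.0 M⁻¹, k = 3.90 × 10⁵ M⁻¹ s⁻¹)
    second complex → free enzyme + target (k = 150 s⁻¹)
    first complex ⇌ loaded enzyme + first product (K = 0.0130 M, k = 76.0 s⁻¹)
    starting material + free enzyme ⇌ first complex (K = 51.0 M⁻¹, k = 1.60 × 10⁵ M⁻¹ s⁻¹)
    free enzyme + impurity → spent catalyst (k = 1.80 × 10⁵ M⁻¹ s⁻¹)

The flask gives 0.67, at 18.5 min. Divided by the gearing, this is a local order of 0.469 in [second substrate] rather than the forecast's 0.8, so the forecast parts from the flask in the local order and not in the gearing. The undoing of first complex into starting material and free enzyme is not why that order lies below one: the simulated run without it gives 0.77, a local order of 0.538 by the same gearing. The step from free enzyme + impurity to spent catalyst accounts for a part of the flask's apparent order in free enzyme, which is 2.3 there against 1.0 in the simulated run without that step.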